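**Retrosynthetic overview**
1. Plakortolide G ⇐ C6–CH3 bond: face-selective C-methylation of a bicyclic methoxy peroxyketal through its peroxycarbenium ion (new step, sets C6).
2. Peroxyketal ⇐ keto-butenolide + H2O2/MeOH: perketalisation, then 6-exo peroxy-Michael closure; the 1,2-dioxane is formed last, onto the preformed butenolide ring, and the cis fusion sets C3 from C4.
3. Keto-butenolide ⇐ methyl-ketone enol silane + 5-acetoxy-5-methylbutenolide: organocatalytic asymmetric substitution sets C4 (new step); the butenolide ring comes from 2-methylfuran and O2.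
4. Methyl ketone ⇐ achiral dienone by organocatalytic transfer hydrogenation (C8, first stereocentre).
5. Dienone ⇐ 1,6-heptadiyne by two Zr-catalysed carboaluminations (benzyl chloride, then acetyl chloride).

Assumption: plakortolide numbering is used (C1 lactone C=O, C3 peroxy CH, C4 lactone C–O, C6 peroxy quaternary C, C8 side-chain methine), and for each chiral catalyst the enantiomer that gives the drawn configuration is meant.

**Step 1**
Reactants: 1 1,6-heptadiyne; 2 benzyl chloride
Product: 4 (E)-(3-methyloct-2-en-7-yn-1-yl)benzene, via alkenylalane 3 (not isolated)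
Conditions: 1 (3 equiv), AlMe3, Cp2ZrCl2 (20 mol%), CH2Cl2, 0 °C to rt; then 2, Pd(PPh3)4 (3 mol%), THF, rt
Reagents that add atoms: trimethylaluminium C[Al](C)C
Why: Negishi Zr-catalysed syn-methylalumination of one terminal alkyne (the excess of 1 limits double reaction) and Pd-catalysed cross-coupling of the alkenylalane with benzyl chloride with retention fix the E-trisubstituted alkene.

**Step 2**
Reactants: 4 (E)-(3-methyloct-2-en-7-yn-1-yl)benzene; 5 acetyl chloride
Product: 7 (3E,8E)-4,8-dimethyl-10-phenyldeca-3,8-dien-2-one, via alkenylalane 6 (not isolated)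
Conditions: AlMe3 (2 equiv), Cp2ZrCl2 (20 mol%), CH2Cl2, rt; then 5, Pd(PPh3)4 (5 mol%), THF, 0 °C
Reagents that add atoms: trimethylaluminium C[Al](C)C
Why: A second Negishi carboalumination on the remaining terminal alkyne (the trisubstituted alkene is inert) and Pd-catalysed acylation of the alkenylalane with retention give the E-enone.

**Step 3**
Reactants: 7 (3E,8E)-4,8-dimethyl-10-phenyldeca-3,8-dien-2-one
Product: 8 (S,E)-4,8-dimethyl-10-phenyldec-8-en-2-one
Conditions: Hantzsch ester (1.2 equiv), valine tert-butyl ester·TRIP phosphate salt (10 mol%), Bu2O, 60 °C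
Reagents that add atoms: none
Why: Organocatalytic iminium-ion transfer hydrogenation (asymmetric counteranion-directed catalysis) in which the primary ammonium phosphate condenses only with the enone and the Hantzsch ester delivers hydride to one face of the β-carbon, setting C8 as S from an achiral substrate while the isolated alkene is untouched.

**Step 4**
Reactants: 8 (S,E)-4,8-dimethyl-10-phenyldec-8-en-2-one
Product: 10 (S,E)-[(4,8-dimethyl-10-phenyldeca-1,8-dien-2-yl)oxy]trimethylsilane, via lithium enolate 9 (not isolated)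
Conditions: LDA, THF, −78 °C; then TMSCl, −78 to 0 °C
Reagents that add atoms: chlorotrimethylsilane C[Si](C)(C)Cl
Why: Kinetic deprotonation by LDA at the less hindered methyl group and O-silylation give the terminal enol silane without touching the β-stereocentre.

**Step 5**
Reactants: 11 2-methylfuran
Product: 14 2-methyl-5-oxo-2,5-dihydrofuran-2-yl acetate (racemic), via endoperoxide 12 (not isolated), via hydroxybutenolide 13 (not isolated)
Conditions: O2, hν, rose bengal (cat.), iPr2NEt, CH2Cl2, −78 °C; then Ac2O, DMAP (cat.), 0 °C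
Reagents that add atoms: dioxygen O=O; acetic anhydride CC(=O)OC(C)=O
Why: Singlet-oxygen [4+2] cycloaddition to the furan, amine-induced Kornblum–DeLaMare opening of the endoperoxide at C5–H to the γ-hydroxybutenolide and O-acetylation give the γ-acetoxybutenolide.

**Step 6**
Reactants: 10 (S,E)-[(4,8-dimethyl-10-phenyldeca-1,8-dien-2-yl)oxy]trimethylsilane; 14 2-methyl-5-oxo-2,5-dihydrofuran-2-yl acetate
Product: 15 (R)-5-[(S,E)-4,8-dimethyl-2-oxo-10-phenyldec-8-en-1-yl]-5-methylfuran-2(5H)-one
Conditions: chiral imidodiphosphorimidate (IDPi) acid (3 mol%), 14 (1.5 equiv), toluene, −60 °C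
Reagents that add atoms: none
Why: Proposed new method: the enol silane silylates the IDPi acid to a silylium Lewis acid that abstracts acetate from 14 (as Me3SiOAc), the planar 5-methyl-2-oxofuran-5-ylium ion is held as a contact ion pair in the confined chiral anion, and the enol silane attacks C5 on the open face to set C4 as R (both enantiomers of 14 converge and the remote C8 centre has no influence); closest known reaction type: IDPi-catalysed Mukaiyama-type substitution of lactol acetates via cyclic oxocarbenium ions, and achiral Lewis-acid Mukaiyama substitution at C5 of γ-acyloxybutenolides.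

**Step 7**
Reactants: 15 (R)-5-[(S,E)-4,8-dimethyl-2-oxo-10-phenyldec-8-en-1-yl]-5-methylfuran-2(5H)-one
Product: 17 (1R,6R)-4-methoxy-6-methyl-4-[(2S,6E)-2,6-dimethyl-8-phenyloct-6-en-1-yl]-2,3,7-trioxabicyclo[4.3.0]nonan-8-one (both C4 epimers), via hydroperoxy ketal 16 (not isolated)
Conditions: urea·H2O2 (5 equiv), Sc(OTf)3 (5 mol%), MeOH, rt; evaporate; then Et2NH (0.3 equiv), CF3CH2OH, rt
Reagents that add atoms: hydrogen peroxide OO; methanol CO
Why: Acid-catalysed perketalisation of the ketone gives the α-methoxy hydroperoxide, whose peroxide then adds 6-exo to the butenolide (intramolecular peroxy-Michael addition), the tether forcing attack on the face of the C5 arm so that the cis ring fusion sets C3 as R from C4, and both ketal epimers are carried on.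

**Step 8**
Reactants: 17 (1R,6R)-4-methoxy-6-methyl-4-[(2S,6E)-2,6-dimethyl-8-phenyloct-6-en-1-yl]-2,3,7-trioxabicyclo[4.3.0]nonan-8-one
Product: 18 plakortolide G = (1R,4R,6R)-4,6-dimethyl-4-[(2S,6E)-2,6-dimethyl-8-phenyloct-6-en-1-yl]-2,3,7-trioxabicyclo[4.3.0]nonan-8-one
Conditions: AlMe3 (4 equiv), CH2Cl2, −78 to −30 °C
Reagents that add atoms: trimethylaluminium C[Al](C)C
Why: Proposed new method: AlMe3 ionises the exocyclic methoxy group to a cyclic peroxycarbenium ion whose half-chair holds the C4–O bond pseudoaxial and C4–CH3 pseudoequatorial, and methyl is delivered axially through a chair-like transition state on the face syn to the lactone oxygen (axial attack on the other face would be syn-diaxial to C4–CH3), so both ketal epimers give the 6R quaternary peroxide; closest known reaction type: Lewis-acid allylation and Mukaiyama alkylation of cyclic peroxyketals via peroxycarbenium ions, and AlMe3 C-methylation of O,O-acetals.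

**Compound list**
1 | 1,6-heptadiyne | C#CCCCC#C | starting material
2 | benzyl chloride | ClCc1ccccc1 | starting material
3 | (E)-dimethyl(2-methylhept-1-en-6-yn-1-yl)alumane | C#CCCC/C(C)=C/[Al](C)C | intermediate
4 | (E)-(3-methyloct-2-en-7-yn-1-yl)benzene | C#CCCC/C(C)=C/Cc1ccccc1 | intermediate
5 | acetyl chloride | CC(Cl)=O | starting material
6 | dimethyl[(1E,6E)-2,6-dimethyl-8-phenylocta-1,6-dien-1-yl]alumane | C/C(=C\Cc1ccccc1)CCC/C(C)=C/[Al](C)C | intermediate
7 | (3E,8E)-4,8-dimethyl-10-phenyldeca-3,8-dien-2-one | C/C(=C\Cc1ccccc1)CCC/C(C)=C/C(C)=O | intermediate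
8 | (S,E)-4,8-dimethyl-10-phenyldec-8-en-2-one | C/C(=C\Cc1ccccc1)CCC[C@H](C)CC(C)=O | intermediate
9 | lithium (S,E)-4,8-dimethyl-10-phenyldeca-1,8-dien-2-olate | C/C(=C\Cc1ccccc1)CCC[C@H](C)CC(=C)[O-].[Li+] | intermediate
10 | (S,E)-[(4,8-dimethyl-10-phenyldeca-1,8-dien-2-yl)oxy]trimethylsilane | C/C(=C\Cc1ccccc1)CCC[C@H](C)CC(=C)O[Si](C)(C)C | intermediate
11 | 2-methylfuran | Cc1ccco1 | starting material
12 | 1-methyl-2,3,7-trioxabicyclo[2.2.1]hept-5-ene | CC12C=CC(OO1)O2 | intermediate
13 | 5-hydroxy-5-methylfuran-2(5H)-one | CC1(O)OC(=O)C=C1 | intermediate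
14 | 2-methyl-5-oxo-2,5-dihydrofuran-2-yl acetate (racemic) | CC(=O)OC1(C)OC(=O)C=C1 | intermediate
15 | (R)-5-[(S,E)-4,8-dimethyl-2-oxo-10-phenyldec-8-en-1-yl]-5-methylfuran-2(5H)-one | C/C(=C\Cc1ccccc1)CCC[C@H](C)CC(=O)C[C@@]1(C)OC(=O)C=C1 | intermediate
16 | (5R)-5-[(4S,8E)-2-hydroperoxy-2-methoxy-4,8-dimethyl-10-phenyldec-8-en-1-yl]-5-methylfuran-2(5H)-one (both ketal epimers) | C/C(=C\Cc1ccccc1)CCC[C@H](C)CC(OC)(OO)C[C@@]1(C)OC(=O)C=C1 | intermediate
17 | (1R,6R)-4-methoxy-6-methyl-4-[(2S,6E)-2,6-dimethyl-8-phenyloct-6-en-1-yl]-2,3,7-trioxabicyclo[4.3.0]nonan-8-one (both C4 epimers) | C/C(=C\Cc1ccccc1)CCC[C@H](C)CC1(OC)C[C@@]2(C)OC(=O)C[C@H]2OO1 | intermediate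
18 | plakortolide G, (1R,4R,6R)-4,6-dimethyl-4-[(2S,6E)-2,6-dimethyl-8-phenyloct-6-en-1-yl]-2,3,7-trioxabicyclo[4.3.0]nonan-8-one | C/C(=C\Cc1ccccc1)CCC[C@H](C)C[C@]1(C)C[C@@]2(C)OC(=O)C[C@H]2OO1 | target

**Step count and risks**
Total steps: 8. Longest linear sequence: 7 (steps 1, 2, 3, 4, 6, 7, 8); step 5 is a one-step side branch.

The three steps most likely to fail:

Step 6 (proposed new step). The acyl-substituted tertiary oxocarbenium ion is electron-poor, the enol silane may instead add in Mukaiyama–Michael fashion to the butenolide, and face control on a tertiary cation is untested. Product 15 is a β-acyloxy ketone and must be kept away from base (E1cB loss of the lactone carboxylate). Fallback with known chemistry, setting out from 10 and coming back at 15: Cu(II)–tBu-box-catalysed Mukaiyama aldol of 10 with methyl pyruvate gives the aldol silyl ether F5. DIBAL at −78 °C reduces the ester to the aldehyde and the ketone to the alcohol, giving the hydroxy aldehyde F6. Ando Z-olefination with ethyl (diphenoxyphosphoryl)acetate gives the Z-enoate F7. Dilute HCl in THF removes the silyl group and closes the lactone to the hydroxy butenolide F8. Dess–Martin oxidation returns to 15.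

Step 8 (proposed new step). AlMe3 may reduce the O–O bond, ionisation may open the ring by loss of the peroxide instead of methoxide, and the facial preference may be modest. Fallback with known chemistry, setting out from 15 and coming back at 18: Takai–Lombardo methylenation (Zn, CH2Br2, TiCl4) gives the methylene compound F9. Mukaiyama–Isayama hydroperoxysilylation (Co(thd)2, O2, Et3SiH), stopped at partial conversion because the side-chain alkene reacts more slowly, gives the triethylsilyl peroxide F10 as both C6 epimers. TBAF frees the peroxide anion, which closes onto the butenolide to give 18 together with 6-epi-plakortolide G F11; the two are separated by HPLC.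

Step 3. Iminium transfer hydrogenation is well established for cyclic enones but has little precedent for acyclic β-methyl-β-alkyl enones, so the ee at C8 may be insufficient. Fallback, setting out from 4 and coming back at 8: carboalumination of 4 to alkenylalane 6 and trapping with paraformaldehyde gives the dienol F1. MnO2 gives the dienal F2. Imidazolidinone-catalysed transfer hydrogenation with Hantzsch ester, which is enantioconvergent for E/Z enals, gives the (S)-aldehyde F3. MeMgBr gives the carbinol F4, and Dess–Martin oxidation returns to 8.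

**Further compounds**
F1 | step 3 | (2E,7E)-3,7-dimethyl-9-phenylnona-2,7-dien-1-ol | C/C(=C\Cc1ccccc1)CCC/C(C)=C/CO
F2 | step 3 | (2E,7E)-3,7-dimethyl-9-phenylnona-2,7-dienal | C/C(=C\Cc1ccccc1)CCC/C(C)=C/C=O
F3 | step 3 | (S,E)-3,7-dimethyl-9-phenylnon-7-enal | C/C(=C\Cc1ccccc1)CCC[C@H](C)CC=O
F4 | step 3 | (4S,8E)-4,8-dimethyl-10-phenyldec-8-en-2-ol (both carbinol epimers) | C/C(=C\Cc1ccccc1)CCC[C@H](C)CC(C)O
F5 | step 6 | methyl (2R,6S,10E)-2,6,10-trimethyl-4-oxo-12-phenyl-2-(trimethylsilyloxy)dodec-10-enoate | C/C(=C\Cc1ccccc1)CCC[C@H](C)CC(=O)C[C@@](C)(O[Si](C)(C)C)C(=O)OC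
F6 | step 6 | (2R,6S,10E)-4-hydroxy-2,6,10-trimethyl-12-phenyl-2-(trimethylsilyloxy)dodec-10-enal (both carbinol epimers) | C/C(=C\Cc1ccccc1)CCC[C@H](C)CC(O)C[C@@](C)(O[Si](C)(C)C)C=O
F7 | step 6 | ethyl (2Z,4R,8S,12E)-6-hydroxy-4,8,12-trimethyl-14-phenyl-4-(trimethylsilyloxy)tetradeca-2,12-dienoate | C/C(=C\Cc1ccccc1)CCC[C@H](C)CC(O)C[C@@](C)(O[Si](C)(C)C)/C=C\C(=O)OCC
F8 | step 6 | (5R)-5-[(4S,8E)-2-hydroxy-4,8-dimethyl-10-phenyldec-8-en-1-yl]-5-methylfuran-2(5H)-one | C/C(=C\Cc1ccccc1)CCC[C@H](C)CC(O)C[C@@]1(C)OC(=O)C=C1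
F9 | step 8 | (R)-5-[(S,E)-4,8-dimethyl-2-methylidene-10-phenyldec-8-en-1-yl]-5-methylfuran-2(5H)-one | C/C(=C\Cc1ccccc1)CCC[C@H](C)CC(=C)C[C@@]1(C)OC(=O)C=C1
F10 | step 8 | (5R)-5-[(4S,8E)-2,4,8-trimethyl-10-phenyl-2-(triethylsilylperoxy)dec-8-en-1-yl]-5-methylfuran-2(5H)-one (both C2 epimers) | C/C(=C\Cc1ccccc1)CCC[C@H](C)CC(C)(OO[Si](CC)(CC)CC)C[C@@]1(C)OC(=O)C=C1
F11 | step 8 | 6-epi-plakortolide G | C/C(=C\Cc1ccccc1)CCC[C@H](C)C[C@@]1(C)C[C@@]2(C)OC(=O)C[C@H]2OO1
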